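**Retrosynthetic overview**
- The target is an isomer of an aromatic prenyl ester. The last step is a ligand-controlled, palladium-catalysed dearomative ester-to-carbon prenyl shift that makes the C6 quaternary centre; the classical route would be base-mediated alkylative dearomatisation with a prenyl halide.
- The prenyl ester comes from alkoxide opening of a tricyclic aryl lactone (ring C), made by a carbene-catalysed annulation of a 6-alkyl-5,7-dihydroxychromanone with 3-phenylpropynal, which sets the benzylic centre.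
- The branched side chain is built on the arene rather than attached as an alkyl halide: C6 Mannich base, ortho-quinone methide, enamine-catalysed α-alkylation of 5-methylhex-5-enal (sets C2′), then Wittig isopropylidenation.
- The cis-2,3-dimethylchromanone (ring B) comes from a quinine-catalysed intramolecular oxa-Michael addition of tigloylphloroglucinol.
- Ring order: ring A (phloroglucinol, bought) → ring B → temporary lactol ring (opened again) → ring C lactone (opened in the last step) → ring A dearomatised last.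

Assumption: the target is taken in the enol tautomer of the given SMILES, and the absolute sense of induction of the triazolium catalyst (step 9) and of the Trost ligand (step 10) is assumed as written; the mirror-image catalyst or ligand would be used in the same step if a test run shows the opposite sense.

**Route**

Step 1
Reactants: 1 ethyl 5-oxohexanoate
Product: 2 ethyl 5-methylhex-5-enoate
Conditions: Ph3PCH3Br (1.3 equiv), KOt-Bu (1.25 equiv), THF, 0 °C to rt
Reagents that add atoms: methyltriphenylphosphonium bromide, C[P+](c1ccccc1)(c1ccccc1)c1ccccc1.[Br-]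
Why: Wittig methylenation, in which the non-stabilised ylide attacks the methyl ketone and leaves the ethyl ester untouched.

Step 2
Reactants: 2 ethyl 5-methylhex-5-enoate
Product: 3 5-methylhex-5-enal
Conditions: i-Bu2AlH (1.1 equiv), CH2Cl2, −78 °C; MeOH, then aq. KNaC4H4O6 (potassium sodium tartrate)
Reagents that add atoms: none
Why: ester-to-aldehyde half-reduction, because the aluminium hemiacetal is stable at −78 °C and collapses only on work-up while the 1,1-disubstituted alkene is inert.

Step 3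
Reactants: 4 phloroglucinol; 5 tigloyl chloride
Product: 6 (2E)-2-methyl-1-(2,4,6-trihydroxyphenyl)but-2-en-1-one
Conditions: AlCl3 (3.5 equiv), PhNO2/CH2Cl2, 0 °C to rt; ice/1 M HCl
Reagents that add atoms: none
Why: Friedel–Crafts C-acylation of a C3-symmetric triol gives a single regioisomer, and the cold acidic conditions keep the enone uncyclised for the asymmetric ring closure that follows.

Step 4
Reactants: 6 (2E)-2-methyl-1-(2,4,6-trihydroxyphenyl)but-2-en-1-one
Product: 7 (2R,3S)-5,7-dihydroxy-2,3-dimethyl-2,3-dihydro-4H-chromen-4-one (cis)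
Conditions: (−)-quinine (20 mol%), PhCl, rt, 48 h; one recrystallisation
Reagents that add atoms: none
Why: cinchona-alkaloid-catalysed intramolecular oxa-Michael addition, in which quinine (quinuclidine nitrogen as base, C9 hydroxyl as hydrogen-bond donor) delivers the phenol oxygen to one face of the tigloyl β-carbon to set C2 (R) and kinetic protonation of the enol from the less hindered face places the C3 methyl cis (S), the outcome known for ortho-tigloylphenols with this catalyst.

Step 5
Reactants: 7 (2R,3S)-5,7-dihydroxy-2,3-dimethyl-2,3-dihydro-4H-chromen-4-one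
Product: 8 (2R,3S)-6-[(dimethylamino)methyl]-5,7-dihydroxy-2,3-dimethyl-2,3-dihydro-4H-chromen-4-one
Conditions: CH2(NMe2)2 (1.05 equiv), i-PrOH/1,4-dioxane, 20 °C
Reagents that add atoms: N,N,N′,N′-tetramethylmethanediamine, CN(C)CN(C)C
Why: phenolic Mannich aminomethylation goes to C6, the carbon between the two hydroxyls, because attack there keeps the chelated 5-OH/4-C=O vinylogous acid intact and both neighbouring OH groups can deliver the iminium ion (C6 selectivity is known for 5,7-dihydroxyflavanonols), and the mild neutral conditions do not epimerise C3.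

Step 6
Reactants: 8 (2R,3S)-6-[(dimethylamino)methyl]-5,7-dihydroxy-2,3-dimethyl-2,3-dihydro-4H-chromen-4-one
Product: 9 1-[(2R,3S)-5,7-dihydroxy-2,3-dimethyl-4-oxo-3,4-dihydro-2H-chromen-6-yl]-N,N,N-trimethylmethanaminium iodide
Conditions: MeI (3 equiv), MeCN, 0 °C to rt, dark; salt collected by filtration
Reagents that add atoms: iodomethane, CI
Why: Menshutkin N-methylation, in which the tertiary amine is far more nucleophilic than the neutral hydrogen-bonded phenols in the absence of base, giving a leaving group (NMe3) that cannot form an enamine later.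

Step 7
Reactants: 9 1-[(2R,3S)-5,7-dihydroxy-2,3-dimethyl-4-oxo-3,4-dihydro-2H-chromen-6-yl]-N,N,N-trimethylmethanaminium iodide; 3 5-methylhex-5-enal
Product: 11 (2R,3S,7S)-5,8-dihydroxy-2,3-dimethyl-7-(3-methylbut-3-en-1-yl)-2,3,7,8-tetrahydro-4H,6H-pyrano[3,2-g]chromen-4-one (lactol; anomer mixture at C8), via ortho-quinone methide 10 (not isolated)
Conditions: 3 (2.5 equiv), (R)-2-[diphenyl(trimethylsilyloxy)methyl]pyrrolidine (20 mol%), NaHCO3 (1.5 equiv), CH2Cl2/H2O (9:1), 0 °C to rt
Reagents that add atoms: none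
Why: Proposed new method: NaHCO3 deprotonates the acidic 7-OH of 9 and NMe3 is expelled to give ortho-quinone methide 10, which is trapped by the (E)-enamine of aldehyde 3 in a formal inverse-demand oxa-[4+2]/Michael addition; the methide carbon approaches the enamine face opposite the bulky CPh2(OSiMe3) group of the (R)-catalyst, which sets the new centre (S) by the usual steric model for diarylprolinol silyl ethers, and hydrolysis of the N,O-aminal releases the lactol and the catalyst; the closest known reactions are enamine-catalysed formal [4+2] α-alkylations of aldehydes with ortho-quinone methides made in situ from 2-(sulfonylalkyl)phenols and the trapping of acylphloroglucinol ortho-quinone methides by electron-rich alkenes.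

Step 8
Reactants: 11 (2R,3S,7S)-5,8-dihydroxy-2,3-dimethyl-7-(3-methylbut-3-en-1-yl)-2,3,7,8-tetrahydro-4H,6H-pyrano[3,2-g]chromen-4-one
Product: 12 (2R,3S)-5,7-dihydroxy-2,3-dimethyl-6-[(2S)-5-methyl-2-(2-methylprop-1-en-1-yl)hex-5-en-1-yl]-2,3-dihydro-4H-chromen-4-one
Conditions: i-PrPPh3I (4.5 equiv), n-BuLi (4.4 equiv), THF, 0 °C; add 11 at −78 °C, then to rt
Reagents that add atoms: isopropyltriphenylphosphonium iodide, CC(C)[P+](c1ccccc1)(c1ccccc1)c1ccccc1.[I-]
Why: Wittig olefination of the lactol through its open hydroxy-aldehyde form, in which excess ylide first turns the phenols into phenoxides (so the chromanone carbonyl and C3–H are deactivated) and the fast low-temperature addition to the aldehyde outruns α-epimerisation of C2′.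

Step 9
Reactants: 12 (2R,3S)-5,7-dihydroxy-2,3-dimethyl-6-[(2S)-5-methyl-2-(2-methylprop-1-en-1-yl)hex-5-en-1-yl]-2,3-dihydro-4H-chromen-4-one; 13 3-phenylprop-2-ynal
Product: 14 (2R,3S,10S)-5-hydroxy-2,3-dimethyl-6-[(2S)-5-methyl-2-(2-methylprop-1-en-1-yl)hex-5-en-1-yl]-10-phenyl-2,3,9,10-tetrahydro-4H,8H-pyrano[2,3-f]chromene-4,8-dione
Conditions: 13 (1.5 equiv), (5aS,10bR)-2-(2,4,6-trimethylphenyl)-5a,10b-dihydro-4H,6H-indeno[2,1-b][1,2,4]triazolo[4,3-d][1,4]oxazin-2-ium chloride (10 mol%), toluene, 40 °C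
Reagents that add atoms: none
Why: N-heterocyclic-carbene redox catalysis turns the ynal into an α,β-unsaturated acyl azolium that engages the acidic 7-OH/C8 "stable enol" in a Coates–Claisen-type annulation as known for naphthols and kojic acids, C8 being the only free ring carbon; the chiral aminoindanol backbone selects the face of the cinnamoyl unit to set the benzylic centre (S), and lactonisation on O7 releases the catalyst.

Step 10
Reactants: 14 (2R,3S,10S)-5-hydroxy-2,3-dimethyl-6-[(2S)-5-methyl-2-(2-methylprop-1-en-1-yl)hex-5-en-1-yl]-10-phenyl-2,3,9,10-tetrahydro-4H,8H-pyrano[2,3-f]chromene-4,8-dione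
Product: 16 (3S)-3-[(2R,3S,6S)-4-hydroxy-2,3-dimethyl-6-(3-methylbut-2-en-1-yl)-6-[(2S)-5-methyl-2-(2-methylprop-1-en-1-yl)hex-5-en-1-yl]-5,7-dioxo-3,5,6,7-tetrahydro-2H-chromen-8-yl]-3-phenylpropanoic acid (CNP0155375.1), via potassium phenoxide prenyl ester 15 (not isolated)
Conditions: 3-methylbut-2-en-1-ol (3 equiv), KH (1.1 equiv), THF, 0 °C to rt, 1 h; then Pd2(dba)3·CHCl3 (2.5 mol%), (1S,2S)-N,N′-bis[2-(diphenylphosphanyl)benzoyl]cyclohexane-1,2-diamine (7.5 mol%), degassed THF, 25–40 °C; 1 M HCl, 0 °C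
Reagents that add atoms: 3-methylbut-2-en-1-ol, CC(C)=CCO
Why: Proposed new method: alkoxide opening of the aryl lactone gives phenoxide 15, whose prenyl ester is an isomer of the target; zerovalent palladium ionises the allylic ester to a carboxylate/(π-prenyl)palladium cation pair and the phenoxide attacks the unsubstituted allyl terminus through C6 (the only ring carbon flanked by two oxygen donors, C8 being shielded by the branched benzylic group), giving the acidic β-triketone as thermodynamic sink while O-prenyl ethers and re-formed prenyl esters re-ionise, and the chiral diphosphine pocket selects the enolate face to set C6 (S); the closest known reactions are Tsuji–Trost dearomative allylation and prenylation of acylphloroglucinols and naphthols, Trost asymmetric prenylation forming quaternary centres, and palladium-catalysed allyl ester cleavage with 1,3-dione allyl acceptors.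

**Compound list**

1 | ethyl 5-oxohexanoate | CCOC(=O)CCCC(C)=O | starting material
2 | ethyl 5-methylhex-5-enoate | CCOC(=O)CCCC(C)=C | intermediate
3 | 5-methylhex-5-enal | C=C(C)CCCC=O | intermediate
4 | phloroglucinol (benzene-1,3,5-triol) | Oc1cc(O)cc(O)c1 | starting material
5 | tigloyl chloride, (2E)-2-methylbut-2-enoyl chloride | C/C=C(\C)C(=O)Cl | starting material
6 | (2E)-2-methyl-1-(2,4,6-trihydroxyphenyl)but-2-en-1-one | C/C=C(\C)C(=O)c1c(O)cc(O)cc1O | intermediate
7 | (2R,3S)-5,7-dihydroxy-2,3-dimethyl-2,3-dihydro-4H-chromen-4-one (cis) | O=C1[C@@H](C)[C@@H](C)Oc2cc(O)cc(O)c12 | intermediate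
8 | (2R,3S)-6-[(dimethylamino)methyl]-5,7-dihydroxy-2,3-dimethyl-2,3-dihydro-4H-chromen-4-one | O=C1[C@@H](C)[C@@H](C)Oc2cc(O)c(CN(C)C)c(O)c12 | intermediate
9 | 1-[(2R,3S)-5,7-dihydroxy-2,3-dimethyl-4-oxo-3,4-dihydro-2H-chromen-6-yl]-N,N,N-trimethylmethanaminium iodide | O=C1[C@@H](C)[C@@H](C)Oc2cc(O)c(C[N+](C)(C)C)c(O)c12.[I-] | intermediate
10 | (2R,3S)-5-hydroxy-2,3-dimethyl-6-methylidene-2,3-dihydro-4H-chromene-4,7(6H)-dione (ortho-quinone methide, not isolated) | O=C1[C@@H](C)[C@@H](C)OC2=CC(=O)C(=C)C(O)=C12 | intermediate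
11 | (2R,3S,7S)-5,8-dihydroxy-2,3-dimethyl-7-(3-methylbut-3-en-1-yl)-2,3,7,8-tetrahydro-4H,6H-pyrano[3,2-g]chromen-4-one (lactol closed on O7, anomer mixture) | C=C(C)CC[C@@H]1C(O)Oc2cc3O[C@H](C)[C@H](C)C(=O)c3c(O)c2C1 | intermediate
12 | (2R,3S)-5,7-dihydroxy-2,3-dimethyl-6-[(2S)-5-methyl-2-(2-methylprop-1-en-1-yl)hex-5-en-1-yl]-2,3-dihydro-4H-chromen-4-one | C=C(C)CC[C@H](C=C(C)C)Cc1c(O)cc2O[C@H](C)[C@H](C)C(=O)c2c1O | intermediate
13 | 3-phenylprop-2-ynal | O=CC#Cc1ccccc1 | starting material
14 | (2R,3S,10S)-5-hydroxy-2,3-dimethyl-6-[(2S)-5-methyl-2-(2-methylprop-1-en-1-yl)hex-5-en-1-yl]-10-phenyl-2,3,9,10-tetrahydro-4H,8H-pyrano[2,3-f]chromene-4,8-dione | C=C(C)CC[C@H](C=C(C)C)Cc1c(O)c2C(=O)[C@@H](C)[C@@H](C)Oc2c3[C@H](c4ccccc4)CC(=O)Oc13 | intermediate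
15 | potassium (2R,3S)-5-hydroxy-2,3-dimethyl-6-[(2S)-5-methyl-2-(2-methylprop-1-en-1-yl)hex-5-en-1-yl]-8-[(1S)-3-[(3-methylbut-2-en-1-yl)oxy]-3-oxo-1-phenylpropyl]-4-oxo-3,4-dihydro-2H-chromen-7-olate (not isolated) | C=C(C)CC[C@H](C=C(C)C)Cc1c(O)c2C(=O)[C@@H](C)[C@@H](C)Oc2c([C@H](c3ccccc3)CC(=O)OCC=C(C)C)c1[O-].[K+] | intermediate
16 | (3S)-3-[(2R,3S,6S)-4-hydroxy-2,3-dimethyl-6-(3-methylbut-2-en-1-yl)-6-[(2S)-5-methyl-2-(2-methylprop-1-en-1-yl)hex-5-en-1-yl]-5,7-dioxo-3,5,6,7-tetrahydro-2H-chromen-8-yl]-3-phenylpropanoic acid | C=C(C)CC[C@H](C=C(C)C)C[C@@]1(CC=C(C)C)C(=O)C2=C(O)[C@@H](C)[C@@H](C)OC2=C([C@@H](CC(=O)O)c2ccccc2)C1=O | target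

**Totals**
- Total step count: 10.
- Longest linear sequence: 8 steps (steps 3–10 from phloroglucinol 4); the aldehyde 3 takes 2 steps and joins at step 7.

**Three steps most likely to fail, with fallbacks**

Step 10 (regio- and face-selective dearomative prenyl shift; the ionisation of a prenyl ester may be slow, and C8 attack or a poor C6 face ratio is possible). The fallback sets out from 14 and comes back at 16. Lactone 14 is opened with K2CO3 in MeOH at 0 °C to methyl (3S)-3-[(2R,3S)-5,7-dihydroxy-2,3-dimethyl-6-[(2S)-5-methyl-2-(2-methylprop-1-en-1-yl)hex-5-en-1-yl]-4-oxo-3,4-dihydro-2H-chromen-8-yl]-3-phenylpropanoate F6. Classical alkylative dearomatisation (prenyl bromide 1.2 equiv, NaOMe 2.2 equiv, MeOH, 0 °C) alkylates the doubly oxygen-flanked C6 without catalyst control. It gives the methyl ester of the target, methyl (3S)-3-[(2R,3S,6S)-4-hydroxy-2,3-dimethyl-6-(3-methylbut-2-en-1-yl)-6-[(2S)-5-methyl-2-(2-methylprop-1-en-1-yl)hex-5-en-1-yl]-5,7-dioxo-3,5,6,7-tetrahydro-2H-chromen-8-yl]-3-phenylpropanoate F7, together with its (6R)-epimer F8. The two are separated by preparative HPLC, and LiOH (THF/H2O, 0 °C) hydrolyses F7 to 16.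

Step 7 (untested enamine trapping of an unsubstituted acylphloroglucinol-type methide; methide oligomerisation or low selectivity at C2′ is possible). The fallback sets out from 9 and comes back at 11.
- Ester 2 is saponified (LiOH, THF/H2O) to 5-methylhex-5-enoic acid F1. Its pivaloyl mixed anhydride is coupled with lithiated (4R)-4-benzyl-1,3-oxazolidin-2-one to give (4R)-4-benzyl-3-(5-methylhex-5-enoyl)-1,3-oxazolidin-2-one F2.
- The sodium (Z)-enolate of F2 (NaN(SiMe3)2, THF, −78 °C, 1.5 equiv) is treated with salt 9 that has been deprotonated with NaN(SiMe3)2 (2 equiv) at −78 °C, so that methide 10 is released in the presence of the enolate.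
- Auxiliary-controlled Michael addition (Evans model, attack anti to the benzyl group) gives (4R)-4-benzyl-3-[(2S)-2-{[(2R,3S)-5,7-dihydroxy-2,3-dimethyl-4-oxochroman-6-yl]methyl}-5-methylhex-5-enoyl]-1,3-oxazolidin-2-one F3.
- On warming, the C7 phenoxide closes onto the imide carbonyl and expels the auxiliary to give (2R,3S,7S)-5-hydroxy-2,3-dimethyl-7-(3-methylbut-3-en-1-yl)-2,3,6,7-tetrahydro-4H,8H-pyrano[3,2-g]chromene-4,8-dione F4.
- i-Bu2AlH (CH2Cl2, −78 °C) reduces F4 to lactol 11.

Step 9 (a hindered acylphloroglucinol phenol is a new substrate class for the carbene-catalysed annulation; low conversion or low face selectivity is possible). The fallback sets out from 12 and comes back at 14. Phenol 12 and 5-benzylidene-2,2-dimethyl-1,3-dioxane-4,6-dione are heated with Yb(OTf)3 (10 mol%) in MeNO2 at 60 °C. Friedel–Crafts conjugate addition at C8, lactonisation on O7 with loss of acetone, and decarboxylation give lactone 14 together with its benzylic epimer (2R,3S,10R)-5-hydroxy-2,3-dimethyl-6-[(2S)-5-methyl-2-(2-methylprop-1-en-1-yl)hex-5-en-1-yl]-10-phenyl-2,3,9,10-tetrahydro-4H,8H-pyrano[2,3-f]chromene-4,8-dione F5. There is no catalyst control, and the two are separated by preparative HPLC.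

**Further compounds**

F1 | step 7 | 5-methylhex-5-enoic acid | C=C(C)CCCC(=O)O
F2 | step 7 | (4R)-4-benzyl-3-(5-methylhex-5-enoyl)-1,3-oxazolidin-2-one | C=C(C)CCCC(=O)N1C(=O)OC[C@H]1Cc1ccccc1
F3 | step 7 | (4R)-4-benzyl-3-[(2S)-2-{[(2R,3S)-5,7-dihydroxy-2,3-dimethyl-4-oxochroman-6-yl]methyl}-5-methylhex-5-enoyl]-1,3-oxazolidin-2-one | C=C(C)CC[C@H](C(=O)N1C(=O)OC[C@H]1Cc1ccccc1)Cc1c(O)cc2O[C@H](C)[C@H](C)C(=O)c2c1O
F4 | step 7 | (2R,3S,7S)-5-hydroxy-2,3-dimethyl-7-(3-methylbut-3-en-1-yl)-2,3,6,7-tetrahydro-4H,8H-pyrano[3,2-g]chromene-4,8-dione | C=C(C)CC[C@@H]1C(=O)Oc2cc3O[C@H](C)[C@H](C)C(=O)c3c(O)c2C1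
F5 | step 9 | (2R,3S,10R)-5-hydroxy-2,3-dimethyl-6-[(2S)-5-methyl-2-(2-methylprop-1-en-1-yl)hex-5-en-1-yl]-10-phenyl-2,3,9,10-tetrahydro-4H,8H-pyrano[2,3-f]chromene-4,8-dione | C=C(C)CC[C@H](C=C(C)C)Cc1c(O)c2C(=O)[C@@H](C)[C@@H](C)Oc2c3[C@@H](c4ccccc4)CC(=O)Oc13
F6 | step 10 | methyl (3S)-3-[(2R,3S)-5,7-dihydroxy-2,3-dimethyl-6-[(2S)-5-methyl-2-(2-methylprop-1-en-1-yl)hex-5-en-1-yl]-4-oxo-3,4-dihydro-2H-chromen-8-yl]-3-phenylpropanoate | C=C(C)CC[C@H](C=C(C)C)Cc1c(O)c2C(=O)[C@@H](C)[C@@H](C)Oc2c([C@H](c3ccccc3)CC(=O)OC)c1O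
F7 | step 10 | methyl (3S)-3-[(2R,3S,6S)-4-hydroxy-2,3-dimethyl-6-(3-methylbut-2-en-1-yl)-6-[(2S)-5-methyl-2-(2-methylprop-1-en-1-yl)hex-5-en-1-yl]-5,7-dioxo-3,5,6,7-tetrahydro-2H-chromen-8-yl]-3-phenylpropanoate | C=C(C)CC[C@H](C=C(C)C)C[C@@]1(CC=C(C)C)C(=O)C2=C(O)[C@@H](C)[C@@H](C)OC2=C([C@@H](CC(=O)OC)c2ccccc2)C1=O
F8 | step 10 | methyl (3S)-3-[(2R,3S,6R)-4-hydroxy-2,3-dimethyl-6-(3-methylbut-2-en-1-yl)-6-[(2S)-5-methyl-2-(2-methylprop-1-en-1-yl)hex-5-en-1-yl]-5,7-dioxo-3,5,6,7-tetrahydro-2H-chromen-8-yl]-3-phenylpropanoate | C=C(C)CC[C@H](C=C(C)C)C[C@]1(CC=C(C)C)C(=O)C2=C(O)[C@@H](C)[C@@H](C)OC2=C([C@@H](CC(=O)OC)c2ccccc2)C1=O
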